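The enabling feature is in the outer ring. Its phenolic O, the ipso carbon, the adjacent ring carbon that carries the bridge and the two bridge CH2 carbons are the five atoms of a furan. Target 21 is therefore a reductively opened 2-arylbenzofuran 18 (retro: re-bond O to the bridge carbon next to the central ring).
Cuts, in order: furan bonds C3–C3a and O–C2 of 18 together, giving O-phenyl oxime 14 of methyl ketone 12. Then the aryl–acetyl bond of 12, giving triflate 9 and butyl vinyl ether 10. Then the central ring–CH2 bond, giving aryllithium 4 and aldehyde 3.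
Forward: all three benzene rings are bought. Compound 1 gains the benzyl arm (steps 1–3), and its two equivalent OH groups are differentiated as OTf and OBn (steps 4–5). The acetyl group (step 6) and the PhO–N= unit (step 7) follow. The furan is the only ring made; it closes in step 8 and is opened again by hydrogen in step 9.
Stereochemistry: 21 has no stereocentre and no stereogenic double bond. The centres in 5, 17 and 20 are transient, racemic and erased.

Key step: step 8

Remark on the chemistry: the target SMILES has no stereodescriptor and the molecule has no stereogenic element, so "single enantiomer" is taken to mean the one achiral compound.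

Step 1
Reactants: 1 5-methoxyresorcinol
Product: 2 1-methoxy-3,5-bis(methoxymethoxy)benzene
Conditions: NaH (2.4 equiv), MOMCl (2.4 equiv), DMF, 0 °C to rt
Reagents that add atoms: chloromethyl methyl ether (MOMCl), COCCl
Why: Williamson-type O-alkylation of both phenoxides installs two acetal ethers that tolerate organolithiums and are the strongest ortho-directing groups on the ring.

Step 2
Reactants: 2 1-methoxy-3,5-bis(methoxymethoxy)benzene; 3 4-(benzyloxy)benzaldehyde
Product: 5 (±)-[4-(benzyloxy)phenyl][4-methoxy-2,6-bis(methoxymethoxy)phenyl]methanol, via aryllithium 4 (not isolated)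
Conditions: n-BuLi (1.1 equiv), THF, 0 °C to rt; 3, −78 to 0 °C; H2O
Reagents that add atoms: none
Why: Directed ortho-metalation followed by 1,2-addition to the aldehyde, in which the C–H flanked by two chelating OMOM groups should be removed in preference to the two C–H sites that have one OMOM and one weaker OMe neighbour, and the carbinol centre is left racemic because step 3 deletes it.

Step 3
Reactants: 5 (±)-[4-(benzyloxy)phenyl][4-methoxy-2,6-bis(methoxymethoxy)phenyl]methanol
Product: 7 2-[4-(benzyloxy)benzyl]-5-methoxybenzene-1,3-diol, via bis-MOM diarylmethane 6 (not isolated)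
Conditions: Et3SiH (3 equiv), TFA (3 equiv), CH2Cl2, −20 to 0 °C; evaporate; conc. HCl (cat.), MeOH, 45 °C
Reagents that add atoms: none
Why: Ionic hydrogenation (silane hydride captures the doubly aryl-stabilised benzhydryl cation) removes the carbinol oxygen without touching the benzyl ether, and acid-catalysed acetal exchange with methanol then completes MOM removal, however much of it has already begun in the TFA stage.

Step 4
Reactants: 7 2-[4-(benzyloxy)benzyl]-5-methoxybenzene-1,3-diol
Product: 8 2-[4-(benzyloxy)benzyl]-3-hydroxy-5-methoxyphenyl trifluoromethanesulfonate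
Conditions: Tf2O (1.0 equiv, slow addition), pyridine (3 equiv), CH2Cl2, −78 to 0 °C; unreacted 7 recovered
Reagents that add atoms: trifluoromethanesulfonic anhydride (Tf2O), O=S(=O)(OS(=O)(=O)C(F)(F)F)C(F)(F)F
Why: O-sulfonylation of a symmetric diol whose two hydroxyls give the same product, where the first triflate group is a strong acceptor that lowers the nucleophilicity of the remaining phenol, so one equivalent at low temperature should give more mono-triflate than the statistical share.

Step 5
Reactants: 8 2-[4-(benzyloxy)benzyl]-3-hydroxy-5-methoxyphenyl trifluoromethanesulfonate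
Product: 9 3-(benzyloxy)-2-[4-(benzyloxy)benzyl]-5-methoxyphenyl trifluoromethanesulfonate
Conditions: BnBr (1.2 equiv), K2CO3 (1.5 equiv), acetone, rt
Reagents that add atoms: benzyl bromide, BrCc1ccccc1
Why: Williamson ether synthesis on the phenol, now more acidic, runs with a mild carbonate base at room temperature, conditions under which aryl triflates persist.

Step 6
Reactants: 9 3-(benzyloxy)-2-[4-(benzyloxy)benzyl]-5-methoxyphenyl trifluoromethanesulfonate; 10 butyl vinyl ether
Product: 12 1-{3-(benzyloxy)-2-[4-(benzyloxy)benzyl]-5-methoxyphenyl}ethan-1-one, via butyl enol ether 11 (not isolated)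
Conditions: 10 (5 equiv), Pd(OAc)2 (5 mol %), dppp (10 mol %), Et3N (2 equiv), DMF, 90 °C; then 1 M HCl, THF, rt
Reagents that add atoms: water, O
Why: Mizoroki–Heck α-arylation of an electron-rich olefin, in which the triflate leaving group and the bidentate ligand enforce the cationic pathway that places the aryl group on the oxygen-bearing carbon, and dilute acid then hydrolyses the enol ether to the methyl ketone while the benzyl ethers stay intact.

Step 7
Reactants: 12 1-{3-(benzyloxy)-2-[4-(benzyloxy)benzyl]-5-methoxyphenyl}ethan-1-one; 13 O-phenylhydroxylamine hydrochloride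
Product: 14 (E)-1-{3-(benzyloxy)-2-[4-(benzyloxy)benzyl]-5-methoxyphenyl}ethan-1-one O-phenyl oxime
Conditions: 13 (1.3 equiv), NaOAc (1.5 equiv), EtOH, 50 °C
Reagents that add atoms: none
Why: Oxime-ether condensation of a ketone with an O-substituted hydroxylamine under acetate buffering should favour the E isomer (OPh anti to the bulky aryl group), and any Z isomer is carried on because both enter the same ene-hydroxylamine in step 8.

Step 8
Reactants: 14 (E)-1-{3-(benzyloxy)-2-[4-(benzyloxy)benzyl]-5-methoxyphenyl}ethan-1-one O-phenyl oxime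
Product: 18 2-{3-(benzyloxy)-2-[4-(benzyloxy)benzyl]-5-methoxyphenyl}benzofuran, via N-trifluoroacetyl ene-hydroxylamine 15 (not isolated), via hydroxyaryl N-acylimine 16 (not isolated), via cyclic N-acyl aminal 17 (not isolated)
Conditions: (CF3CO)2O (3 equiv), CH2Cl2, 0 to 40 °C; aq. NaHCO3
Reagents that add atoms: none
Why: Trifluoroacetylation of the oxime nitrogen and loss of a methyl proton give 15, whose weak N–O bond breaks in a chair-like [3,3]-sigmatropic shift that joins the former methyl carbon to an ortho C–H carbon of the phenoxy ring, and re-aromatisation delivers 16. The freed phenol oxygen adds to the activated C=N carbon in a 5-exo-trig closure (17), and the trifluoroacetic acid released in the acylation expels trifluoroacetamide, which aromatises the furan. The closest known reaction type is the O-aryl oxime route to benzofurans, which parallels the Fischer indole synthesis with oxygen in place of the aniline nitrogen; its acylation-triggered variant is established for acetophenone O-aryl oximes and runs well below the temperatures of the mineral-acid version, so both benzyl ethers and the electron-rich diarylmethane should survive. The selectivity needed is one enolisable site and one kind of ortho carbon: the methyl group is the only α-C–H donor (the diarylmethane CH2 is not α to the C=N), and the unsubstituted phenoxy ring offers two equivalent ortho positions. No stereocentre remains, since the aminal carbon of 17 is racemic and becomes sp2 on elimination.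

Step 9
Reactants: 18 2-{3-(benzyloxy)-2-[4-(benzyloxy)benzyl]-5-methoxyphenyl}benzofuran
Product: 21 2-(4-hydroxybenzyl)-3-[2-(2-hydroxyphenyl)ethyl]-5-methoxyphenol (CNP0260198.0), via debenzylated benzofuran 19 (not isolated), via debenzylated dihydrobenzofuran 20 (not isolated)
Conditions: H2 (5 bar), 20 wt % Pd(OH)2/C, AcOH–EtOAc 1:1, 50 °C
Reagents that add atoms: none
Why: Heterogeneous hydrogenation and hydrogenolysis, in which the aryl benzyl ethers should cleave first, the furan C2=C3 bond is then saturated, and the resulting cyclic secondary benzyl aryl ether loses its C2–O bond in the acidic medium with the phenol as leaving group, while the diarylmethane and bibenzyl C–C bonds and the aryl methyl ether are inert.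

Compound list
1 | 5-methoxyresorcinol | COc1cc(O)cc(O)c1 | starting material
2 | 1-methoxy-3,5-bis(methoxymethoxy)benzene | COCOc1cc(OC)cc(OCOC)c1 | intermediate
3 | 4-(benzyloxy)benzaldehyde | O=Cc1ccc(OCc2ccccc2)cc1 | starting material
4 | [4-methoxy-2,6-bis(methoxymethoxy)phenyl]lithium (not isolated) | [Li]c1c(OCOC)cc(OC)cc1OCOC | intermediate
5 | (±)-[4-(benzyloxy)phenyl][4-methoxy-2,6-bis(methoxymethoxy)phenyl]methanol (racemic) | COCOc1cc(OC)cc(OCOC)c1C(O)c1ccc(OCc2ccccc2)cc1 | intermediate
6 | 2-[4-(benzyloxy)benzyl]-5-methoxy-1,3-bis(methoxymethoxy)benzene (not isolated) | COCOc1cc(OC)cc(OCOC)c1Cc1ccc(OCc2ccccc2)cc1 | intermediate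
7 | 2-[4-(benzyloxy)benzyl]-5-methoxybenzene-1,3-diol | COc1cc(O)c(Cc2ccc(OCc3ccccc3)cc2)c(O)c1 | intermediate
8 | 2-[4-(benzyloxy)benzyl]-3-hydroxy-5-methoxyphenyl trifluoromethanesulfonate | COc1cc(O)c(Cc2ccc(OCc3ccccc3)cc2)c(OS(=O)(=O)C(F)(F)F)c1 | intermediate
9 | 3-(benzyloxy)-2-[4-(benzyloxy)benzyl]-5-methoxyphenyl trifluoromethanesulfonate | COc1cc(OCc2ccccc2)c(Cc2ccc(OCc3ccccc3)cc2)c(OS(=O)(=O)C(F)(F)F)c1 | intermediate
10 | butyl vinyl ether | C=COCCCC | starting material
11 | 1-(benzyloxy)-2-[4-(benzyloxy)benzyl]-3-(1-butoxyvinyl)-5-methoxybenzene (not isolated) | C=C(OCCCC)c1cc(OC)cc(OCc2ccccc2)c1Cc1ccc(OCc2ccccc2)cc1 | intermediate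
12 | 1-{3-(benzyloxy)-2-[4-(benzyloxy)benzyl]-5-methoxyphenyl}ethan-1-one | CC(=O)c1cc(OC)cc(OCc2ccccc2)c1Cc1ccc(OCc2ccccc2)cc1 | intermediate
13 | O-phenylhydroxylamine hydrochloride | NOc1ccccc1.Cl | starting material
14 | (E)-1-{3-(benzyloxy)-2-[4-(benzyloxy)benzyl]-5-methoxyphenyl}ethan-1-one O-phenyl oxime | C/C(=N\Oc1ccccc1)c1cc(OC)cc(OCc2ccccc2)c1Cc1ccc(OCc2ccccc2)cc1 | intermediate
15 | N-(1-{3-(benzyloxy)-2-[4-(benzyloxy)benzyl]-5-methoxyphenyl}vinyl)-2,2,2-trifluoro-N-phenoxyacetamide (not isolated) | C=C(N(Oc1ccccc1)C(=O)C(F)(F)F)c1cc(OC)cc(OCc2ccccc2)c1Cc1ccc(OCc2ccccc2)cc1 | intermediate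
16 | N-[1-{3-(benzyloxy)-2-[4-(benzyloxy)benzyl]-5-methoxyphenyl}-2-(2-hydroxyphenyl)ethylidene]-2,2,2-trifluoroacetamide (not isolated) | O=C(N=C(Cc1ccccc1O)c1cc(OC)cc(OCc2ccccc2)c1Cc1ccc(OCc2ccccc2)cc1)C(F)(F)F | intermediate
17 | (±)-N-(2-{3-(benzyloxy)-2-[4-(benzyloxy)benzyl]-5-methoxyphenyl}-2,3-dihydrobenzofuran-2-yl)-2,2,2-trifluoroacetamide (racemic, not isolated) | O=C(NC1(Cc2ccccc2O1)c1cc(OC)cc(OCc2ccccc2)c1Cc1ccc(OCc2ccccc2)cc1)C(F)(F)F | intermediate
18 | 2-{3-(benzyloxy)-2-[4-(benzyloxy)benzyl]-5-methoxyphenyl}benzofuran | COc1cc(OCc2ccccc2)c(Cc2ccc(OCc3ccccc3)cc2)c(-c2cc3ccccc3o2)c1 | intermediate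
19 | 3-(benzofuran-2-yl)-2-(4-hydroxybenzyl)-5-methoxyphenol (not isolated) | COc1cc(O)c(Cc2ccc(O)cc2)c(-c2cc3ccccc3o2)c1 | intermediate
20 | (±)-3-(2,3-dihydrobenzofuran-2-yl)-2-(4-hydroxybenzyl)-5-methoxyphenol (racemic, not isolated) | COc1cc(O)c(Cc2ccc(O)cc2)c(C2Cc3ccccc3O2)c1 | intermediate
21 | 2-(4-hydroxybenzyl)-3-[2-(2-hydroxyphenyl)ethyl]-5-methoxyphenol (CNP0260198.0, achiral) | COc1cc(O)c(Cc2ccc(O)cc2)c(CCc2ccccc2O)c1 | target

Total step count: 9. Longest linear sequence: 9 steps (1 to 21); compounds 3, 10 and 13 are bought and enter directly.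

Steps most likely to fail

Step 9. The reduction may stall after debenzylation. Saturation of the furan double bond next to an ortho-substituted aryl group can be slow. The secondary benzylic C–O bond may also resist cleavage, because the oxygen substituents on its aryl group sit meta and give no electronic help.
Fallback: set out from 18 and separate the two events using non-catalytic chemistry. Ionic hydrogenation (Et3SiH, TFA, CH2Cl2, rt) protonates C3 and delivers hydride to the C2 oxocarbenium ion. This gives (±)-2-{3-(benzyloxy)-2-[4-(benzyloxy)benzyl]-5-methoxyphenyl}-2,3-dihydrobenzofuran F1. Dissolving-metal reduction (Li, NH3–THF, −78 °C, NH4Cl quench; Birch-type benzylic ether cleavage) then breaks the ring C2–O bond and both benzyl ethers in one operation. The resulting phenoxides protect the rings from over-reduction. The route is rejoined at 21.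

Step 8. N-acylation or tautomerisation at the crowded ketimine may be slow. In that case hydrolysis back to the ketone, arrest at the aminal stage, or trifluoroacetylation of the enamide carbon or of an electron-rich ring could compete with the sigmatropic shift.
Fallback: set out from triflate 9 and bring in the heterocycle ready-made. Suzuki–Miyaura coupling is run with commercial benzofuran-2-ylboronic acid (OB(O)c1cc2ccccc2o1; XPhos-ligated Pd precatalyst, K3PO4, THF–H2O, 40 °C). These mild conditions are chosen to outrun protodeboronation. The route is rejoined at 18, and no compound outside the list arises (entry F0).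

Step 6. Olefin insertion at the hindered, electron-rich aryl–palladium centre may be slow. Intramolecular C–H palladation of the neighbouring benzyl ring, or loss of the triflate group by hydrolysis, could then compete.
Fallback: set out from 9 and replace insertion by transmetalation. Stille coupling is run with tributyl(1-ethoxyvinyl)stannane (C=C(OCC)[Sn](CCCC)(CCCC)CCCC; Pd(PPh3)4, LiCl, dioxane, 100 °C, no base). This gives 1-(benzyloxy)-2-[4-(benzyloxy)benzyl]-3-(1-ethoxyvinyl)-5-methoxybenzene F2. Hydrolysis with 1 M HCl in THF rejoins the route at 12.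

Further compounds
F1 | step 9 | (±)-2-{3-(benzyloxy)-2-[4-(benzyloxy)benzyl]-5-methoxyphenyl}-2,3-dihydrobenzofuran | COc1cc(OCc2ccccc2)c(Cc2ccc(OCc3ccccc3)cc2)c(C2Cc3ccccc3O2)c1
F0 | step 8 | none | none
F2 | step 6 | 1-(benzyloxy)-2-[4-(benzyloxy)benzyl]-3-(1-ethoxyvinyl)-5-methoxybenzene | C=C(OCC)c1cc(OC)cc(OCc2ccccc2)c1Cc1ccc(OCc2ccccc2)cc1
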